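**Retrosynthetic overview**

- Locants (germacranolide numbering): C1 ketone, C2=C3 enol ether, C4(Me)=C5 Z-alkene, C6 lactone carbinol, C7, C8 (ester), C9 (OH), C10 (quaternary, Me), C11(=C13)–C12 lactone; the ring oxygen bridges C3 and C10.
- Enabling feature: C10 is the sp3 carbon of the five-membered O–C3=C2–C1(=O)–C10 furanone ring, α to the C1 ketone, and its neighbour C9 is a carbinol. As an α-diazo ketone carbon it can therefore first accept the C3 oxygen of a C1–C3 1,3-dicarbonyl and then, as the derived 3-hydroxyfuran, add to a C9 aldehyde.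
- Key disconnection: ring O–C10 and C9–C10 in one operation, which opens the oxygen-bridged ten-membered carbocycle (oxabicyclo[6.2.1]) to an acyclic α'-diazo-1,3-diketone aldehyde that carries only the γ-lactone.
- Further disconnections: C2–C3 (aldol of 3-diazobutan-2-one with a Z-enal, then oxidation), O8–acyl, C5–C6 (Nozaki–Hiyama–Kishi with a Z-vinyl iodide), C7–C8 (D-proline cross-aldol), C11=C13 (Eschenmoser methylenation).
- Ring order: γ-lactone first (step 6); furanone and ten-membered carbocycle together in the last step (step 14).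

Key step: step 14

Remark: 13/14 (C11) and 21/22 (C3) are carried as epimer mixtures at a centre that later becomes sp2, and (2R)-2-methylbutanoic acid is taken as a purchasable starting material.

**Step 1**
Reactants: 1 prop-2-yn-1-ol
Product: 3 (Z)-3-iodo-2-methylprop-2-en-1-ol, via alkenylmagnesium alkoxide 2 (not isolated)
Conditions: MeMgBr (2.5 equiv), CuI (10 mol %), Et2O/THF, −10 → 23 °C; then I2, −20 → 0 °C
Reagents that add atoms: methylmagnesium bromide C[Mg]Br; iodine II
Why: Copper-catalysed anti-carbomagnesiation of the propargylic magnesium alkoxide (Duboudin–Jousseaume reaction) puts methyl on the internal carbon and magnesium on the terminal carbon cis to the CH2O arm, so iodinolysis with retention should give the Z-iodide.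

**Step 2**
Reactants: 3 (Z)-3-iodo-2-methylprop-2-en-1-ol
Product: 4 triethyl{[(2Z)-3-iodo-2-methylprop-2-en-1-yl]oxy}silane
Conditions: Et3SiCl, imidazole, CH2Cl2, 0 °C
Reagents that add atoms: chlorotriethylsilane CC[Si](Cl)(CC)CC
Why: Standard silyl ether formation on a primary allylic alcohol; no stereocentre is involved and the alkene geometry is untouched.

**Step 3**
Reactants: 5 3-methylpentane-2,4-dione
Product: 6 3-diazobutan-2-one
Conditions: 4-acetamidobenzenesulfonyl azide, DBU, MeCN, 0 → 23 °C (product kept as a solution)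
Reagents that add atoms: 4-acetamidobenzenesulfonyl azide CC(=O)Nc1ccc(cc1)S(=O)(=O)N=[N+]=[N-]
Why: Regitz deacylative diazo transfer: the enolate of the 2-methyl-1,3-diketone attacks the sulfonyl azide and the adduct fragments with transfer of one acetyl group to the sulfonamide nitrogen, leaving the α-diazo ketone.

**Step 4**
Reactants: 7 methyl 4-oxobutanoate; 8 [(tert-butyldimethylsilyl)oxy]acetaldehyde
Product: 9 methyl (3R,4S)-5-[(tert-butyldimethylsilyl)oxy]-3-formyl-4-hydroxypentanoate
Conditions: D-proline (10 mol %), DMF, 4 °C, slow addition of 7 to 8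
Reagents that add atoms: none
Why: Proline-catalysed direct cross-aldol (enamine catalysis, Houk–List transition state) in which the alkyl aldehyde 7 is the enamine donor and the α-silyloxy aldehyde 8 the acceptor; the D-catalyst should give the anti aldol with the C7 and C8 centres (3R,4S), the mirror image of the L-proline sense.

**Step 5**
Reactants: 9 methyl (3R,4S)-5-[(tert-butyldimethylsilyl)oxy]-3-formyl-4-hydroxypentanoate
Product: 10 methyl (3R,4S)-5-[(tert-butyldimethylsilyl)oxy]-3-formyl-4-[(triethylsilyl)oxy]pentanoate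
Conditions: Et3SiOTf, 2,6-lutidine, CH2Cl2, −78 °C
Reagents that add atoms: triethylsilyl trifluoromethanesulfonate CC[Si](CC)(CC)OS(=O)(=O)C(F)(F)F
Why: Silyl triflate/lutidine silylation of the β-hydroxy aldehyde is fast at low temperature, which should avoid retro-aldol, elimination and lactonisation; the stereocentres are untouched.

**Step 6**
Reactants: 10 methyl (3R,4S)-5-[(tert-butyldimethylsilyl)oxy]-3-formyl-4-[(triethylsilyl)oxy]pentanoate; 4 triethyl{[(2Z)-3-iodo-2-methylprop-2-en-1-yl]oxy}silane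
Product: 12 (4S,5R)-4-{(1S)-2-[(tert-butyldimethylsilyl)oxy]-1-[(triethylsilyl)oxy]ethyl}-5-{(1Z)-2-methyl-3-[(triethylsilyl)oxy]prop-1-en-1-yl}oxolan-2-one, via hydroxy ester 11 (not isolated)
Conditions: CrCl2 (4 equiv), NiCl2 (2 mol %), DMSO, 23 °C; then PPTS (cat.), PhMe, 40 °C
Reagents that add atoms: none
Why: Nozaki–Hiyama–Kishi coupling adds the alkenylchromium species to the aldehyde with retention of the Z geometry; the new C6 carbinol should be set by Felkin–Anh attack anti to the C8 branch, reinforced by the 1,3-anti preference of the β-silyloxy group in this 2,3-anti aldehyde, and the γ-hydroxy ester then closes to the trans-lactone.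

**Step 7**
Reactants: 12 the trans-lactone
Product: 15 (4S,5R)-4-{(1S)-2-[(tert-butyldimethylsilyl)oxy]-1-[(triethylsilyl)oxy]ethyl}-3-methylidene-5-{(1Z)-2-methyl-3-[(triethylsilyl)oxy]prop-1-en-1-yl}oxolan-2-one, via Mannich base 13 (not isolated), via ammonium iodide 14 (not isolated)
Conditions: LiN(iPr)2, THF, −78 °C; CH2=NMe2 I, −78 → 0 °C; then MeI, THF, 23 °C; then NaHCO3, H2O/CH2Cl2
Reagents that add atoms: N,N-dimethylmethyleneiminium iodide (Eschenmoser's salt) C=[N+](C)C.[I-]
Why: Eschenmoser methylenation: the lactone enolate is aminomethylated (Mannich reaction), and quaternisation followed by β-elimination gives the exocyclic methylene, which removes the transient C11 stereocentre.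

**Step 8**
Reactants: 15 the bis(triethylsilyl) methylene lactone
Product: 16 (4R,5R)-4-{(1S)-2-[(tert-butyldimethylsilyl)oxy]-1-hydroxyethyl}-5-[(1Z)-3-hydroxy-2-methylprop-1-en-1-yl]-3-methylideneoxolan-2-one
Conditions: PPTS (0.2 equiv), MeOH/CH2Cl2 (1:1), 0 °C
Reagents that add atoms: none
Why: Acid-catalysed methanolysis should cleave the two triethylsilyl ethers much faster than the primary tert-butyldimethylsilyl ether (graded acid lability of silyl ethers), without touching any stereocentre.

**Step 9**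
Reactants: 16 the diol
Product: 17 (2Z)-3-[(2R,3R)-3-{(1S)-2-[(tert-butyldimethylsilyl)oxy]-1-hydroxyethyl}-4-methylidene-5-oxooxolan-2-yl]-2-methylprop-2-enal
Conditions: MnO2 (20 equiv), CH2Cl2, 23 °C
Reagents that add atoms: none
Why: MnO2 oxidises only the primary allylic alcohol (chemoselective allylic oxidation) under neutral conditions that should keep the Z-enal geometry and leave the secondary C8 alcohol.

**Step 10**
Reactants: 17 the hydroxy enal; 18 (2R)-2-methylbutanoic acid
Product: 19 (1S)-2-[(tert-butyldimethylsilyl)oxy]-1-{(2R,3S)-4-methylidene-2-[(1Z)-2-methyl-3-oxoprop-1-en-1-yl]-5-oxooxolan-3-yl}ethyl (2R)-2-methylbutanoate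
Conditions: iPrN=C=NiPr, DMAP (0.2 equiv), CH2Cl2, 0 → 23 °C
Reagents that add atoms: none
Why: Steglich esterification of the only free (secondary, C8) alcohol; the ester stereocentre comes from acid 18, and carbodiimide/DMAP activation at low temperature should not epimerise it.

**Step 11**
Reactants: 19 the ester enal; 6 3-diazobutan-2-one
Product: 21 (1S)-2-[(tert-butyldimethylsilyl)oxy]-1-{(2R,3S)-2-[(1Z)-6-diazo-3-hydroxy-2-methyl-5-oxohept-1-en-1-yl]-4-methylidene-5-oxooxolan-3-yl}ethyl (2R)-2-methylbutanoate, via lithium enolate 20 (not isolated)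
Conditions: 6, LiN(SiMe3)2, THF, −78 °C, 30 min; then 19, −78 °C; AcOH quench at −78 °C
Reagents that add atoms: none
Why: Kinetic deprotonation of the methyl group of 6 (its diazo carbon bears no hydrogen) gives the α'-enolate, whose directed aldol 1,2-addition to the enal at −78 °C should outrun conjugate addition to either acceptor; the new C3 carbinol forms as an epimer mixture that is erased in step 13.

**Step 12**
Reactants: 21 the diazo β-hydroxy ketone silyl ether
Product: 22 (1S)-1-{(2R,3S)-2-[(1Z)-6-diazo-3-hydroxy-2-methyl-5-oxohept-1-en-1-yl]-4-methylidene-5-oxooxolan-3-yl}-2-hydroxyethyl (2R)-2-methylbutanoate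
Conditions: Bu4NF, AcOH (1:1), THF, 0 °C
Reagents that add atoms: none
Why: Fluoride cleavage of the primary silyl ether, buffered with acetic acid so that acyl migration from O8 to O9, retro-aldol of the β-hydroxy ketone and loss of the diazo group should all be avoided.

**Step 13**
Reactants: 22 the diol
Product: 23 (1S)-1-{(2R,3S)-2-[(1Z)-6-diazo-2-methyl-3,5-dioxohept-1-en-1-yl]-4-methylidene-5-oxooxolan-3-yl}-2-oxoethyl (2R)-2-methylbutanoate
Conditions: Dess–Martin periodinane (2.5 equiv), NaHCO3, CH2Cl2, 0 → 23 °C; used at once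
Reagents that add atoms: none
Why: Dess–Martin oxidation converts both alcohols in one operation (allylic C3 carbinol to the 1,3-diketone, primary C9 alcohol to the α-acyloxy aldehyde) under buffered, non-basic conditions that a diazo ketone tolerates; the C3 epimers converge.

**Step 14**
Reactants: 23 the α'-diazo-1,3-diketone aldehyde
Product: 25 CNP0146060.1, via 3-hydroxyfuran 24 (not isolated)
Conditions: Rh2(OPiv)4 (2 mol %), (PhO)2P(O)OH (10 mol %), 4 Å MS, CH2Cl2, 0 °C, syringe-pump addition of 23 (final 1 mM)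
Reagents that add atoms: none
Why: Proposed new method: dirhodium tetrapivalate removes N2 from the α-diazo ketone, the C3 oxygen of the enolisable C1–C2–C3 dicarbonyl attacks the electrophilic carbenoid carbon C10, and the resulting cyclic ylide collapses by proton shift to the aromatic 3-hydroxyfuran 24, which then adds through C10 to the tethered α-acyloxy aldehyde C9 with the phosphate acting as proton shuttle. The closest known reactions are the rhodium-catalysed cyclisation of α'-diazo-1,3-diketones to 3(2H)-furanones, the aldol-type interception of carbene-derived protic ylides or enols by aldehydes, and 2-selective aldol additions of 3-oxyfurans; their combination in a medium-ring closure is the new element. The furanone closes as a five-membered ring by oxygen-to-carbenoid attack, and the ten-membered carbocycle closes by a 10-exo-trig addition of the enol carbon to the aldehyde, which turns the ring oxygen into the one-atom bridge of the oxabicyclo[6.2.1] system. C10 should be controlled by the tether, because the Z-C4=C5 bond and the trans-lactone with fixed C6, C7 and C8 can fold the chain back over only one furan face; C9 should be controlled by a closed, hydrogen-bonded transition state with the aldehyde hydrogen over the furan and C7 antiperiplanar to the forming bond, giving the 8,9-syn (9R) carbinol. The step needs oxygen attack at C10 to beat 1,2-hydride shift from the C10 methyl, cyclopropanation of the methylene lactone and attack by other carbonyl oxygens, which the five-membered reach of the dicarbonyl oxygen, the bulky carboxylate catalyst and the low temperature should secure. It also needs C10 rather than C2 to be the nucleophilic furan carbon (the position flanked by ring oxygen and hydroxyl) and ring closure to beat oligomerisation (slow addition, high dilution).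

**Compound list**

1 | prop-2-yn-1-ol | C#CCO | starting material
2 | bromomagnesium (Z)-3-(bromomagnesio)-2-methylprop-2-en-1-olate | Br[Mg]/C=C(/C)CO[Mg]Br | intermediate
3 | (Z)-3-iodo-2-methylprop-2-en-1-ol | I/C=C(/C)CO | intermediate
4 | triethyl{[(2Z)-3-iodo-2-methylprop-2-en-1-yl]oxy}silane | I/C=C(/C)CO[Si](CC)(CC)CC | intermediate
5 | 3-methylpentane-2,4-dione | CC(=O)C(C)C(C)=O | starting material
6 | 3-diazobutan-2-one | CC(=O)C(C)=[N+]=[N-] | intermediate
7 | methyl 4-oxobutanoate | COC(=O)CCC=O | starting material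
8 | [(tert-butyldimethylsilyl)oxy]acetaldehyde | O=CCO[Si](C)(C)C(C)(C)C | starting material
9 | methyl (3R,4S)-5-[(tert-butyldimethylsilyl)oxy]-3-formyl-4-hydroxypentanoate | COC(=O)C[C@@H](C=O)[C@H](O)CO[Si](C)(C)C(C)(C)C | intermediate
10 | methyl (3R,4S)-5-[(tert-butyldimethylsilyl)oxy]-3-formyl-4-[(triethylsilyl)oxy]pentanoate | COC(=O)C[C@@H](C=O)[C@H](O[Si](CC)(CC)CC)CO[Si](C)(C)C(C)(C)C | intermediate
11 | methyl (3S,4R,5Z)-3-{(1S)-2-[(tert-butyldimethylsilyl)oxy]-1-[(triethylsilyl)oxy]ethyl}-4-hydroxy-6-methyl-7-[(triethylsilyl)oxy]hept-5-enoate | COC(=O)C[C@@H]([C@H](O)/C=C(/C)CO[Si](CC)(CC)CC)[C@H](O[Si](CC)(CC)CC)CO[Si](C)(C)C(C)(C)C | intermediate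
12 | (4S,5R)-4-{(1S)-2-[(tert-butyldimethylsilyl)oxy]-1-[(triethylsilyl)oxy]ethyl}-5-{(1Z)-2-methyl-3-[(triethylsilyl)oxy]prop-1-en-1-yl}oxolan-2-one | C1C(=O)O[C@H](/C=C(/C)CO[Si](CC)(CC)CC)[C@H]1[C@H](O[Si](CC)(CC)CC)CO[Si](C)(C)C(C)(C)C | intermediate
13 | 3-[(dimethylamino)methyl] derivative of lactone 12 (Mannich base, C11 epimers) | CN(C)CC1C(=O)O[C@H](/C=C(/C)CO[Si](CC)(CC)CC)[C@H]1[C@H](O[Si](CC)(CC)CC)CO[Si](C)(C)C(C)(C)C | intermediate
14 | 3-[(trimethylammonio)methyl] derivative of lactone 12, iodide (C11 epimers) | C[N+](C)(C)CC1C(=O)O[C@H](/C=C(/C)CO[Si](CC)(CC)CC)[C@H]1[C@H](O[Si](CC)(CC)CC)CO[Si](C)(C)C(C)(C)C.[I-] | intermediate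
15 | (4S,5R)-4-{(1S)-2-[(tert-butyldimethylsilyl)oxy]-1-[(triethylsilyl)oxy]ethyl}-3-methylidene-5-{(1Z)-2-methyl-3-[(triethylsilyl)oxy]prop-1-en-1-yl}oxolan-2-one | C=C1C(=O)O[C@H](/C=C(/C)CO[Si](CC)(CC)CC)[C@H]1[C@H](O[Si](CC)(CC)CC)CO[Si](C)(C)C(C)(C)C | intermediate
16 | (4R,5R)-4-{(1S)-2-[(tert-butyldimethylsilyl)oxy]-1-hydroxyethyl}-5-[(1Z)-3-hydroxy-2-methylprop-1-en-1-yl]-3-methylideneoxolan-2-one | C=C1C(=O)O[C@H](/C=C(/C)CO)[C@H]1[C@H](O)CO[Si](C)(C)C(C)(C)C | intermediate
17 | (2Z)-3-[(2R,3R)-3-{(1S)-2-[(tert-butyldimethylsilyl)oxy]-1-hydroxyethyl}-4-methylidene-5-oxooxolan-2-yl]-2-methylprop-2-enal | C=C1C(=O)O[C@H](/C=C(/C)C=O)[C@H]1[C@H](O)CO[Si](C)(C)C(C)(C)C | intermediate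
18 | (2R)-2-methylbutanoic acid | CC[C@@H](C)C(=O)O | starting material
19 | (1S)-2-[(tert-butyldimethylsilyl)oxy]-1-{(2R,3S)-4-methylidene-2-[(1Z)-2-methyl-3-oxoprop-1-en-1-yl]-5-oxooxolan-3-yl}ethyl (2R)-2-methylbutanoate | C=C1C(=O)O[C@H](/C=C(/C)C=O)[C@H]1[C@H](OC(=O)[C@H](C)CC)CO[Si](C)(C)C(C)(C)C | intermediate
20 | lithium 3-diazobut-1-en-2-olate | [Li]OC(=C)C(C)=[N+]=[N-] | intermediate
21 | (1S)-2-[(tert-butyldimethylsilyl)oxy]-1-{(2R,3S)-2-[(1Z)-6-diazo-3-hydroxy-2-methyl-5-oxohept-1-en-1-yl]-4-methylidene-5-oxooxolan-3-yl}ethyl (2R)-2-methylbutanoate (C3 carbinol epimers) | C=C1C(=O)O[C@H](/C=C(/C)C(O)CC(=O)C(C)=[N+]=[N-])[C@H]1[C@H](OC(=O)[C@H](C)CC)CO[Si](C)(C)C(C)(C)C | intermediate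
22 | (1S)-1-{(2R,3S)-2-[(1Z)-6-diazo-3-hydroxy-2-methyl-5-oxohept-1-en-1-yl]-4-methylidene-5-oxooxolan-3-yl}-2-hydroxyethyl (2R)-2-methylbutanoate (C3 carbinol epimers) | C=C1C(=O)O[C@H](/C=C(/C)C(O)CC(=O)C(C)=[N+]=[N-])[C@H]1[C@H](OC(=O)[C@H](C)CC)CO | intermediate
23 | (1S)-1-{(2R,3S)-2-[(1Z)-6-diazo-2-methyl-3,5-dioxohept-1-en-1-yl]-4-methylidene-5-oxooxolan-3-yl}-2-oxoethyl (2R)-2-methylbutanoate | C=C1C(=O)O[C@H](/C=C(/C)C(=O)CC(=O)C(C)=[N+]=[N-])[C@H]1[C@H](OC(=O)[C@H](C)CC)C=O | intermediate
24 | (1S)-1-{(2R,3S)-2-[(1Z)-2-(4-hydroxy-5-methylfuran-2-yl)prop-1-en-1-yl]-4-methylidene-5-oxooxolan-3-yl}-2-oxoethyl (2R)-2-methylbutanoate | C=C1C(=O)O[C@H](/C=C(/C)c2cc(O)c(C)o2)[C@H]1[C@H](OC(=O)[C@H](C)CC)C=O | intermediate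
25 | CNP0146060.1, (4Z,6R,7S,8S,9R,10R)-9-hydroxy-8-[(2R)-2-methylbutanoyloxy]-1-oxo-3,10-epoxygermacra-2,4,11(13)-trien-12,6-olide | C=C1C(=O)O[C@@H]2/C=C(/C)C3=CC(=O)[C@](C)(O3)[C@H](O)[C@@H](OC(=O)[C@H](C)CC)[C@@H]12 | target

**Totals**

Total step count: 14. Longest linear sequence: 11 steps (7 and 8 to 25, steps 4–14).

**Steps most likely to fail**

1. Step 14 (Proposed new method). The carbenoid may be lost to 1,2-hydride shift from the C10 methyl before the oxygen attacks. The hydroxyfuran may ketonise or oligomerise faster than it closes the ten-membered ring. Facial selection at C9 and C10 rests on a folding model with no close precedent and may be poor. The fallback sets out from 23 and separates the two bond formations with known chemistry. Rh2(OAc)4 alone in CH2Cl2 at ordinary concentration should stop at the 2-methyl-3(2H)-furanone aldehyde F1 (carbonyl-ylide formation and proton shift, C10 epimers). Me3SiOTf/Et3N at −78 °C should then give the aromatic 3-(trimethylsilyloxy)furan F2. An intramolecular Mukaiyama aldol at the furan 2-position (BF3·OEt2, or MgBr2·OEt2 to test a chelated aldehyde, CH2Cl2, 1 mM, −78 °C) with aqueous work-up that removes the silyl group would return to the route at 25.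

2. Step 11. The lithium enolate may add in a conjugate sense to the methylene lactone or the enal, or act as a base at C8, instead of adding 1,2 to the aldehyde. The fallback sets out from 19 and makes the C2–C3 bond by acylation instead of aldol addition. Pinnick oxidation (NaClO2, NaH2PO4, 2-methyl-2-butene) would give the Z-enoic acid F3, and 1H-benzotriazole/SOCl2 its N-acylbenzotriazole F4. Soft-enolisation C-acylation of 6 (MgBr2·OEt2, iPr2NEt, CH2Cl2) should give the diazo diketone silyl ether F5 directly at the diketone oxidation level. Bu4NF/AcOH would free the primary alcohol F6, and a single Dess–Martin oxidation would return to the route at 23.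

3. Step 13. Once the 1,3-diketone has formed, excess periodinane may oxidise its enolised C2 methylene, and the new α-acyloxy aldehyde may epimerise or suffer acyl migration during the longer exposure that a double oxidation needs. The fallback sets out from 22 and oxidises the two alcohols one after the other with reagents that each touch only one of them. TEMPO (cat.)/PhI(OAc)2 in CH2Cl2 should oxidise the primary C9 alcohol to the hydroxy aldehyde F7, and MnO2 should then oxidise the allylic C3 carbinol, returning to the route at 23.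

**Further compounds**

F1 | step 14 | (1S)-1-{(2R,3S)-2-[(1Z)-2-(5-methyl-4-oxo-4,5-dihydrofuran-2-yl)prop-1-en-1-yl]-4-methylidene-5-oxooxolan-3-yl}-2-oxoethyl (2R)-2-methylbutanoate (C10 epimers) | C=C1C(=O)O[C@H](/C=C(/C)C2=CC(=O)C(C)O2)[C@H]1[C@H](OC(=O)[C@H](C)CC)C=O
F2 | step 14 | (1S)-1-{(2R,3S)-2-[(1Z)-2-{5-methyl-4-[(trimethylsilyl)oxy]furan-2-yl}prop-1-en-1-yl]-4-methylidene-5-oxooxolan-3-yl}-2-oxoethyl (2R)-2-methylbutanoate | C=C1C(=O)O[C@H](/C=C(/C)c2cc(O[Si](C)(C)C)c(C)o2)[C@H]1[C@H](OC(=O)[C@H](C)CC)C=O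
F3 | step 11 | (2Z)-3-[(2R,3S)-3-{(1S)-2-[(tert-butyldimethylsilyl)oxy]-1-[(2R)-2-methylbutanoyloxy]ethyl}-4-methylidene-5-oxooxolan-2-yl]-2-methylprop-2-enoic acid | C=C1C(=O)O[C@H](/C=C(/C)C(=O)O)[C@H]1[C@H](OC(=O)[C@H](C)CC)CO[Si](C)(C)C(C)(C)C
F4 | step 11 | N-acylbenzotriazole of acid F3 (1-acyl-1H-benzotriazole) | C=C1C(=O)O[C@H](/C=C(/C)C(=O)n2nnc3ccccc23)[C@H]1[C@H](OC(=O)[C@H](C)CC)CO[Si](C)(C)C(C)(C)C
F5 | step 11 | (1S)-2-[(tert-butyldimethylsilyl)oxy]-1-{(2R,3S)-2-[(1Z)-6-diazo-2-methyl-3,5-dioxohept-1-en-1-yl]-4-methylidene-5-oxooxolan-3-yl}ethyl (2R)-2-methylbutanoate | C=C1C(=O)O[C@H](/C=C(/C)C(=O)CC(=O)C(C)=[N+]=[N-])[C@H]1[C@H](OC(=O)[C@H](C)CC)CO[Si](C)(C)C(C)(C)C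
F6 | step 11 | (1S)-1-{(2R,3S)-2-[(1Z)-6-diazo-2-methyl-3,5-dioxohept-1-en-1-yl]-4-methylidene-5-oxooxolan-3-yl}-2-hydroxyethyl (2R)-2-methylbutanoate | C=C1C(=O)O[C@H](/C=C(/C)C(=O)CC(=O)C(C)=[N+]=[N-])[C@H]1[C@H](OC(=O)[C@H](C)CC)CO
F7 | step 13 | (1S)-1-{(2R,3S)-2-[(1Z)-6-diazo-3-hydroxy-2-methyl-5-oxohept-1-en-1-yl]-4-methylidene-5-oxooxolan-3-yl}-2-oxoethyl (2R)-2-methylbutanoate (C3 carbinol epimers) | C=C1C(=O)O[C@H](/C=C(/C)C(O)CC(=O)C(C)=[N+]=[N-])[C@H]1[C@H](OC(=O)[C@H](C)CC)C=O
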